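In the teal run a small charge of Q had to work through a large charge of Z, so I began from the balance of Q: free Q plus Q held on Z stays equal to what was charged, and each Q serves many Z in turn.

| setting | teal | ochre | grey | amber |
|---|---|---|---|---|
| Z | 0.300 M | 0.150 M | 0.450 M | 0.900 M |
| Q | 6.00 × 10⁻⁴ M | 6.00 × 10⁻⁴ M | 6.00 × 10⁻⁴ M | 0.00180 M |
| time |  |  |  | 4.9 min |

| run | time / min | [Z] / M |
|---|---|---|
| teal run | 0.37 | 0.273 |
| teal run | 1.1 | 0.248 |
| teal run | 2.2 | 0.199 |
| teal run | 3.4 | 0.151 |
| teal run | 4.9 | 0.094 |
| ochre run | 0.37 | 0.137 |
| ochre run | 1.1 | 0.115 |
| ochre run | 2.2 | 0.079 |
| ochre run | 3.4 | 0.050 |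
| ochre run | 4.9 | 0.027 |
| grey run | 0.37 | 0.429 |
| grey run | 1.1 | 0.381 |
| grey run | 2.2 | 0.320 |
| grey run | 3.4 | 0.255 |
| grey run | 4.9 | 0.192 |

(standard deviation of a reading: 0.003 M)

- Overall: Z -> X, with Q as catalyst.
- Constant volume, constant temperature.
- What is held in complexes is read along with the free species.
- An order is taken over about fifteen percent of the charge, up and down.

- reaction order in [Z] at the outset, round the charge of the teal run, defined at two percent of the Z turned into X (one fixed amount of X, the same in the runs compared)
- the ochre run starts with 0.150 M less of Z than the teal run, and with no X. Compared where both hold the same amount of Z, once fifteen percent of what the ochre run was charged with has turned into X, is the ochre run faster, slower or alike (within a tenth)?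
- Z in the amber run at 4.9 min, as a share of the Z charged
- which of these the readings show (an uncatalysed path runs beside / the product kills the catalyst / the catalyst rests as a dimer)

I folded the charges into the load N, Z charged over Q charged, the substrate-to-catalyst ratio. For the teal run N is 500, the Z to be cleared per Q charged. Let s be the share of the charge left, ν the turnovers per Q per minute, and k the constant of any first-order path beside Q; then ds/dt = −ν/N − ks. Two flasks at one temperature, with equal N and equal ν, therefore keep equal s. The amber run has N = 500, the same as teal, so I carried over teal's reading at 4.9 min, s = 31.3 %.

I then tested whether ν stays put as Z changes. Between the early grey run and the middle of the teal run, the slope of rate against Z read 0.0994 /min, but within the ochre run, from middle to late, it read 0.294 /min, which is steeper. So ν sags at low Z, and one number was not enough. At equal s the amber run holds 3.00 times teal's Z, so I committed to amber ending below teal's 31.3 %.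

The forecast put amber at 32 %, within 25 % to 40 % and higher than my mark, with order 0.55, alike at equal Z, and the choice that an uncatalysed path runs beside, holding that “the catalysed term triples and the background does not”. The flask gave 24.0 % for amber, below my mark, with order 0.50, alike at equal Z, and the finding that an uncatalysed path runs beside.

    Q + Z ⇌ QZ, settled at all times (14.50 /M)
    QZ → X + Q (67.20 /min)
    Z → X (0.06480 /min)

At load 500, the amber run's 24.0 % means Z lost at 77.6 /min per Q on average, faster than the constant of the step QZ → X + Q, 67.2 /min. The excess belongs to the path Z → X: without it amber keeps 41.0 %, which is 60.2 /min per Q, below that constant. In the teal run, half of the charge went in 3.35 min, which at load 500 is 74.6 /min per Q on average, again above it.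

(The data are calculated for substances that don't exist; scatter was added.)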